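## Retrosynthetic overview

1. Colleterpenol (17) comes from macrocycle 16 by reductive removal of two allylic PhS groups (C1 and C17). No stereocentre is touched.
2. Key step: 16 comes from the linear C30 epoxide 15. The C1 thioallyl anion opens the trisubstituted epoxide at C14 by SN2. This forms C1–C14, closes the 14-membered ring, inverts C14 and releases the C15 tertiary alcohol.
3. Backside opening by the allylic arm gives the target's C14/C15 relationship only from the Z-olefin-derived epoxide. The E-olefin epoxide would give the C15 epimer.
4. 15 comes from epoxy triflate 10 and lithiated geranyl phenyl sulfide 12 (C16–C17). 10 comes from Sharpless epoxidation of the Z-allylic alcohol 8, which sets both stereocentres.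
5. 8 comes from a B-alkyl Suzuki coupling (C13–C14) of the farnesol-derived diene 5 with (Z)-3-iodo-2-methylprop-2-en-1-ol 7. Ring order: oxirane in step 7, then the only carbocycle in step 13.

Assumption: polyprenyl numbering is used. The ring is C1–C14 (C14 is the ring CH), C15 is the carbinol carbon and C16–C24 is the side chain. On this numbering the target is (14R,15S). The PhS-bearing carbons C17 and C1 form as epimer mixtures and are erased in the last step.

## Route

**Step 1**
Reactants: 1, (2E,6E)-farnesol
Product: 2, (2E,6E)-farnesyl TBS ether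
Conditions: TBSCl, imidazole, DMF, 0 °C → rt
Reagents that add atoms: TBSCl, CC(C)(C)[Si](C)(C)Cl
Why: Standard silyl protection masks the C1 allylic alcohol so it cannot direct or suffer the later oxidations, and the TBS ether tolerates ylide, borane, Pd and organolithium steps.

**Step 2**
Reactants: 2
Product: 3, (2E,6E,10E)-12-(TBSO)-2,6,10-trimethyldodeca-2,6,10-trien-1-ol
Conditions: SeO2 (0.2 equiv), t-BuOOH (3 equiv), salicylic acid (0.1 equiv), CH2Cl2, 0 °C → rt, stopped at partial conversion, 2 recycled
Reagents that add atoms: SeO2, O=[Se]=O, and t-BuOOH, CC(C)(C)OO (one O)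
Why: Sharpless–Umbreit SeO2 allylic oxidation (ene reaction, then [2,3]-shift) attacks the most electron-rich terminal isopropylidene and hydroxylates only its E-methyl group, leaving the internal olefins and the silyl ether intact.

**Step 3**
Reactants: 3
Product: 4, the corresponding (2E,6E,10E)-trienal (C12 aldehyde)
Conditions: MnO2, CH2Cl2, rt
Reagents that add atoms: none
Why: Chemoselective MnO2 oxidation of the allylic alcohol gives the E-enal without olefin isomerisation and converges any over-oxidised material from step 2.

**Step 4**
Reactants: 4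
Product: 5, TBS ether of (2E,6E,10E)-3,7,11-trimethyltrideca-2,6,10,12-tetraen-1-ol
Conditions: Ph3PCH3Br, n-BuLi, THF, −78 → 0 °C
Reagents that add atoms: methyltriphenylphosphonium bromide, C[P+](c1ccccc1)(c1ccccc1)c1ccccc1.[Br-] (CH2 = C13)
Why: Wittig methylenation of the enal adds C13 and gives the terminal 1,3-diene with the C10=C11 E-geometry unchanged.

**Step 5**
Reactants: 6, propargyl alcohol
Product: 7, (Z)-3-iodo-2-methylprop-2-en-1-ol
Conditions: MeMgBr (2.5 equiv), CuI (cat.), Et2O/THF, −10 °C → rt; then I2
Reagents that add atoms: MeMgBr, C[Mg]Br; iodine, II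
Why: In this Duboudin-type Cu-catalysed anti-carbomagnesiation the alkoxide directs Me to the internal carbon and Mg to the terminal carbon within a five-membered oxamagnesacycle, so iodinolysis with retention places I cis to CH2OH (Z).

**Step 6**
Reactants: 5 and 7
Product: 8, (2Z,6E,10E,14E)-16-(TBSO)-2,6,10,14-tetramethylhexadeca-2,6,10,14-tetraen-1-ol
Conditions: 5, 9-BBN, THF, 0 °C → rt; then 7, Pd(dppf)Cl2 (5 mol %), AsPh3, Cs2CO3, DMF/H2O, rt
Reagents that add atoms: none (9-BBN delivers only H)
Why: 9-BBN hydroborates only the monosubstituted terminus of the diene, and the B-alkyl Suzuki–Miyaura coupling forms C13–C14 with retention of vinyl iodide geometry, giving the Z-trisubstituted allylic alcohol.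

**Step 7**
Reactants: 8
Product: 9, {(2S,3R)-3-[(3E,7E,11E)-13-(TBSO)-3,7,11-trimethyltrideca-3,7,11-trien-1-yl]-2-methyloxiran-2-yl}methanol, i.e. (14R,15S)
Conditions: Ti(OiPr)4, L-(+)-DET, t-BuOOH (anhydrous), 4 Å MS, CH2Cl2, −20 °C
Reagents that add atoms: t-BuOOH, CC(C)(C)OO (epoxide O)
Why: Katsuki–Sharpless asymmetric epoxidation is hydroxyl-directed, so only C14=C15 reacts, and L-(+)-DET (same facial sense as nerol → (2S,3R)) sets C15 as S (final) and C14 as R (to be inverted), with about 90% ee typical for (Z)-2-methylalk-2-en-1-ols.

**Step 8**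
Reactants: 9
Product: 10, the primary triflate of 9
Conditions: Tf2O, 2,6-lutidine, CH2Cl2, −78 °C, used crude
Reagents that add atoms: triflic anhydride, O=S(=O)(OS(=O)(=O)C(F)(F)F)C(F)(F)F
Why: Low-temperature triflation activates the neopentyl-like alcohol, and the epoxy triflate survives brief handling because ionisation is disfavoured next to the oxirane and C15 carries no β-hydrogen for elimination.

**Step 9**
Reactants: 11, geranyl bromide
Product: 12, geranyl phenyl sulfide
Conditions: PhSH, K2CO3, DMF, 0 °C → rt
Reagents that add atoms: thiophenol, Sc1ccccc1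
Why: SN2 thioetherification of the primary allylic bromide proceeds without allylic transposition or E/Z erosion.

**Step 10**
Reactants: 10 and 12
Product: 13, the C16–C17 coupled epoxide (C17–SPh as an epimer mixture, C1–OTBS)
Conditions: 12, n-BuLi, DABCO, THF, −78 → −20 °C; then 10, −78 °C
Reagents that add atoms: none
Why: In this Biellmann-type alkylation the sulfur-stabilised allyllithium reacts at its α-carbon with the primary triflate much faster than with the trisubstituted epoxide, so C14 and C15 are untouched and the new C17 centre is erased in step 14.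

**Step 11**
Reactants: 13
Product: 14, the C1 allylic alcohol
Conditions: TBAF, THF, 0 °C
Reagents that add atoms: none
Why: Fluoride desilylation liberates the alcohol, and the epoxide, sulfide and olefins are inert to TBAF.

**Step 12**
Reactants: 14
Product: 15, the linear (14R,15S)-14,15-epoxy 1,17-bis(phenyl sulfide)
Conditions: PhSSPh, n-Bu3P, THF, rt
Reagents that add atoms: diphenyl disulfide, c1ccc(SSc2ccccc2)cc1 (PhS)
Why: The Hata disulfide/phosphine reaction replaces the primary allylic OH via an alkoxyphosphonium salt and SN2 attack by thiolate under neutral conditions, with no allylic shift and no epoxide opening.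

**Step 13 (key step)**
Reactants: 15
Product: 16, the 14-membered carbocycle with a free C15–OH and PhS at C1 and C17. It has the same spatial arrangement at C14 and C15 as the target; C14 is formally S here only because the SPh group raises the CIP priority of C1.
Conditions: n-BuLi (1.1 equiv), DABCO (2 equiv), THF (0.002 M), −78 °C, then slowly → 0 °C; aq NH4Cl
Reagents that add atoms: none
Why: In this Kodama–Ito-type macrocyclisation the unhindered C1–H2 is lithiated in preference to the tertiary C17–H, and the α-carbon of the thioallyllithium attacks the less substituted epoxide carbon C14 from the back, so C14 inverts, the C15–O bond is retained and the Z-derived epoxide delivers the (14R,15S) relationship; the same closure is known for terminal Me2C-epoxides in nephthenol-type cembranoids.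

**Step 14**
Reactants: 16
Product: 17, colleterpenol
Conditions: Li, EtNH2, THF, −78 °C; solid NH4Cl quench
Reagents that add atoms: none
Why: Dissolving-metal reductive desulfurisation cleaves both allylic C–S bonds and the allyl anions are protonated at the less substituted terminus, which keeps E-C2=C3 and E-C18=C19 in place and leaves the isolated olefins, the alkoxide and both stereocentres untouched.

## Compound list

| No. | Name | SMILES | Role |
|---|---|---|---|
| 1 | (2E,6E)-farnesol | `CC(C)=CCC/C(C)=C/CC/C(C)=C/CO` | starting material |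
| 2 | farnesyl TBS ether | `CC(C)=CCC/C(C)=C/CC/C(C)=C/CO[Si](C)(C)C(C)(C)C` | intermediate |
| 3 | 12-hydroxyfarnesyl TBS ether (all E) | `OC/C(C)=C/CC/C(C)=C/CC/C(C)=C/CO[Si](C)(C)C(C)(C)C` | intermediate |
| 4 | 12-oxofarnesyl TBS ether (all E) | `O=C/C(C)=C/CC/C(C)=C/CC/C(C)=C/CO[Si](C)(C)C(C)(C)C` | intermediate |
| 5 | C1–C13 tetraene TBS ether | `C=C/C(C)=C/CC/C(C)=C/CC/C(C)=C/CO[Si](C)(C)C(C)(C)C` | intermediate |
| 6 | propargyl alcohol | `C#CCO` | starting material |
| 7 | (Z)-3-iodo-2-methylprop-2-en-1-ol | `OC/C(C)=C\I` | intermediate |
| 8 | (2Z,6E,10E,14E)-16-TBSO-tetraenol | `OC/C(C)=C\CC/C(C)=C/CC/C(C)=C/CC/C(C)=C/CO[Si](C)(C)C(C)(C)C` | intermediate |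
| 9 | (2S,3R)-epoxy alcohol | `OC[C@]1(C)O[C@@H]1CC/C(C)=C/CC/C(C)=C/CC/C(C)=C/CO[Si](C)(C)C(C)(C)C` | intermediate |
| 10 | epoxy triflate | `FC(F)(F)S(=O)(=O)OC[C@]1(C)O[C@@H]1CC/C(C)=C/CC/C(C)=C/CC/C(C)=C/CO[Si](C)(C)C(C)(C)C` | intermediate |
| 11 | geranyl bromide | `CC(C)=CCC/C(C)=C/CBr` | starting material |
| 12 | geranyl phenyl sulfide | `CC(C)=CCC/C(C)=C/CSc1ccccc1` | intermediate |
| 13 | C30 epoxide, C17–SPh, C1–OTBS | `CC(C)=CCC/C(C)=C/C(Sc1ccccc1)C[C@]1(C)O[C@@H]1CC/C(C)=C/CC/C(C)=C/CC/C(C)=C/CO[Si](C)(C)C(C)(C)C` | intermediate |
| 14 | C30 epoxide, C17–SPh, C1–OH | `CC(C)=CCC/C(C)=C/C(Sc1ccccc1)C[C@]1(C)O[C@@H]1CC/C(C)=C/CC/C(C)=C/CC/C(C)=C/CO` | intermediate |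
| 15 | C30 epoxide, 1,17-bis(SPh) | `CC(C)=CCC/C(C)=C/C(Sc1ccccc1)C[C@]1(C)O[C@@H]1CC/C(C)=C/CC/C(C)=C/CC/C(C)=C/CSc1ccccc1` | intermediate |
| 16 | macrocyclic hydroxy bis-sulfide | `CC(C)=CCC/C(C)=C/C(Sc1ccccc1)C[C@](C)(O)[C@H]1C(Sc2ccccc2)/C=C(\C)CC/C=C(\C)CC/C=C(\C)CC1` | intermediate |
| 17 | colleterpenol | `CC(C)=CCC/C(C)=C/CC[C@](C)(O)[C@H]1C/C=C(\C)CC/C=C(\C)CC/C=C(\C)CC1` | target |

## Step count

- Total steps: 14
- Longest linear sequence: 12 (steps 1–4, 6–8, 10–14). Steps 5 and 9 are one-step side branches.

## Steps most likely to fail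

1. **Step 13, macrocyclisation.**
   - Risks: slow attack on a hindered internal epoxide, oligomerisation, and C17 lithiation followed by 3-exo cyclopropane formation.
   - Fallback: make the stereodefining opening intermolecular and close the ring at an easier bond.
     - Build the geraniol-derived (C5–C16) analogue of 13.
     - Open its epoxide with lithiated (E)-4-(TBSO)-3-methylbut-2-enyl phenyl sulfide (C1–C4).
     - Close C4–C5 by intramolecular alkylation of a C5 allylic sulfone anion with the C4 allylic bromide.
2. **Step 10, substitution at the neopentyl-like epoxy triflate.**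
   - Risks: attack at sulfur of the triflate, γ-alkylation, and triflate decomposition.
   - Fallback: cyclise first and add the side chain afterwards.
     - Protect the C16–OH of 9 as a TBDPS ether and selectively unmask C1.
     - Run steps 12 and 13.
     - Convert the resulting 15,16-diol into the 15,16-epoxide (TsCl, then K2CO3; the C15–O bond is untouched).
     - Open its unhindered CH2 with lithiated 12.
3. **Step 14, double reductive desulfurisation.**
   - Risks: olefin migration or E/Z leakage on protonation of the allyl anions.
   - Fallback: replace the dissolving-metal reduction with Pd-catalysed hydride delivery.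
     - Oxidise 16 chemoselectively to the bis-sulfone with (NH4)6Mo7O24/H2O2.
     - Remove both allylic sulfonyl groups by Pd(0)-catalysed hydride substitution (PdCl2(dppp), LiHBEt3), which delivers H to the less substituted π-allyl terminus with retention of geometry.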